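The target is opened at the C4–C4a bond of the bottom flavan unit. In that unit C4 carries only hydrogens and sits between the oxygenated C3 and C4a of ring A, which is what results when an electron-rich arene carbon attacks the CH2 end of a monosubstituted epoxide. A gold-catalysed epoxy–arene cyclisation therefore closes the bottom pyran ring in one operation, fixes the 4→8 link and frees the 3-OH for the last galloylation, while C2 and C3 stay as set. Its precursor is the benzylated, bromine-capped 4β→6 top–middle digallate whose middle C4 bears a dibenzylated phloroglucinol ring, etherified at the ortho oxygen with a (1R,2R)-1-aryl-2,3-epoxypropyl group.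

Key step: step 11

Remark: 3,4,5-tris(benzyloxy)benzoic acid, 3,5-bis(benzyloxy)phenol and 3,4-bis(benzyloxy)benzaldehyde are taken from the catalogue (benzyl ethers of gallic acid, phloroglucinol and 3,4-dihydroxybenzaldehyde); the top unit is given a C8 bromine like the middle unit, so that one brominated monomer serves both units and the top unit cannot attack itself through C8, and both bromines leave in the last step.

Step 1
Reactants: 1 (−)-epicatechin
Product: 2 5,7,3',4'-tetra-O-benzyl-(−)-epicatechin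
Conditions: BnBr (4.4 equiv), K2CO3, DMF, 0 °C → rt, Ar
Reagents that add atoms: benzyl bromide, BrCc1ccccc1
Why: Williamson etherification, in which carbonate deprotonates only the four phenols, so these are benzylated while the secondary 3-OH and the C2/C3 stereocenters stay as they are.

Step 2
Reactants: 2 5,7,3',4'-tetra-O-benzyl-(−)-epicatechin
Product: 3 8-bromo-5,7,3',4'-tetra-O-benzyl-(−)-epicatechin
Conditions: NBS (1.0 equiv), CH2Cl2, −78 °C → rt
Reagents that add atoms: N-bromosuccinimide, O=C1CCC(=O)N1Br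
Why: Electrophilic aromatic bromination, which at low temperature should go to C8 of ring A, the most nucleophilic carbon (ortho to the ring oxygen and to a benzyloxy group), and stop at the monobromide.

Step 3
Reactants: 3 8-bromo-5,7,3',4'-tetra-O-benzyl-(−)-epicatechin
Product: 4 8-bromo-4β-(2-ethoxyethoxy)-5,7,3',4'-tetra-O-benzyl-epicatechin
Conditions: DDQ (2 equiv), HOCH2CH2OEt (5 equiv), CH2Cl2, rt
Reagents that add atoms: 2-ethoxyethanol, CCOCCO
Why: DDQ benzylic oxidation, in which hydride abstraction from C4 gives the cation stabilised by ring A and the alcohol adds on the face anti to the C2 aryl and C3 hydroxyl groups, so the new C4 stereocenter is 4β (3,4-trans).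

Step 4
Reactants: 4 8-bromo-4β-(2-ethoxyethoxy)-5,7,3',4'-tetra-O-benzyl-epicatechin; 5 3,4,5-tris(benzyloxy)benzoic acid
Product: 6 8-bromo-4β-(2-ethoxyethoxy)-5,7,3',4'-tetra-O-benzyl-epicatechin 3-O-[3,4,5-tris(benzyloxy)benzoate]
Conditions: 5 (1.5 equiv), DCC, DMAP, CH2Cl2, rt
Reagents that add atoms: none
Why: Steglich esterification of the only hydroxyl; the benzylic ether at C4 and the aryl bromide are inert to carbodiimide and DMAP, and no stereocenter is involved.

Step 5
Reactants: 6 8-bromo-4β-(2-ethoxyethoxy)-5,7,3',4'-tetra-O-benzyl-epicatechin 3-O-[3,4,5-tris(benzyloxy)benzoate]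
Product: 7 8-bromo-4β-[(2,6-dimethylphenyl)thio]-5,7,3',4'-tetra-O-benzyl-epicatechin 3-O-[3,4,5-tris(benzyloxy)benzoate]
Conditions: 2,6-Me2C6H3SH (3 equiv), BF3·OEt2 (0.5 equiv), CH2Cl2, −78 → −30 °C
Reagents that add atoms: 2,6-dimethylbenzenethiol, Cc1cccc(C)c1S
Why: Lewis-acid-mediated SN1 exchange of oxygen for sulfur at C4 through the flavan-4-yl cation, in which the 3-O-galloyl group shields the α face by acyloxonium participation, so the thiol enters from the β face and the 3,4-trans sulfide should result.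

Step 6
Reactants: 7 8-bromo-4β-[(2,6-dimethylphenyl)thio]-5,7,3',4'-tetra-O-benzyl-epicatechin 3-O-[3,4,5-tris(benzyloxy)benzoate]; 6 8-bromo-4β-(2-ethoxyethoxy)-5,7,3',4'-tetra-O-benzyl-epicatechin 3-O-[3,4,5-tris(benzyloxy)benzoate]
Product: 8 4β→6 dimer: top unit (8-bromo-tetra-O-benzyl-epicatechin 3-O-tribenzylgallate) bonded from C4 (β) to C6 of the middle unit (8-bromo-4β-(2-ethoxyethoxy)-tetra-O-benzyl-epicatechin 3-O-tribenzylgallate)
Conditions: 6 (2.5 equiv, excess recovered), I2, Ag2O, 4 Å MS, CH2Cl2, −78 → −20 °C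
Reagents that add atoms: none
Why: Thiophilic iodine activation of the hindered aryl sulfide gives the C4 cation, which the only free ring-A carbon of 6 (C6, since C8 is brominated) captures in the Friedel–Crafts interflavan coupling of procyanidin synthesis; the ether leaving group of 6 is inert to the soft promoter, the excess of 6 outcompetes the C6 positions of 7 and 8, and attack anti to the participating 3-O-galloyl group sets the new C4 stereocenter as 4β (3,4-trans).

Step 7
Reactants: 8 4β→6 dimer with the 4β-(2-ethoxyethoxy) group on the middle unit; 9 3,5-bis(benzyloxy)phenol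
Product: 10 4β→6 dimer whose middle C4 carries a β-[2-hydroxy-4,6-bis(benzyloxy)phenyl] group
Conditions: 9 (3 equiv), BF3·OEt2 (0.5 equiv), CH2Cl2, −78 → −30 °C
Reagents that add atoms: none
Why: Hard Lewis acid ionisation of the ethoxyethyl ether and Friedel–Crafts arylation of the C4 cation by the phenol at its C2 (flanked by OH and one benzyloxy group and thus less hindered than C4 between two benzyloxy groups, the same preference that favours C8 over C6 in flavans), with attack on the β face anti to the 3-O-galloyl group giving the 3,4-trans bond.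

Step 8
Reactants: 11 3,4-bis(benzyloxy)benzaldehyde
Product: 12 rac-1-[3,4-bis(benzyloxy)phenyl]prop-2-en-1-ol
Conditions: CH2=CHMgBr, THF, 0 °C; aq. NH4Cl
Reagents that add atoms: vinylmagnesium bromide, C=C[Mg]Br
Why: Grignard 1,2-addition to the aromatic aldehyde; the carbinol is made as a racemate on purpose, since step 9 resolves it.

Step 9
Reactants: 12 rac-1-[3,4-bis(benzyloxy)phenyl]prop-2-en-1-ol
Product: 13 (S)-[3,4-bis(benzyloxy)phenyl][(2R)-oxiran-2-yl]methanol (erythro)
Conditions: Ti(OiPr)4 (10 mol %), L-(+)-diisopropyl tartrate (15 mol %), t-BuOOH (0.45 equiv), 4 Å MS, CH2Cl2, −20 °C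
Reagents that add atoms: tert-butyl hydroperoxide, CC(C)(C)OO
Why: Sharpless kinetic resolution, in which the titanium tartrate catalyst epoxidises the (R)-alcohol much faster than the (S)-alcohol and delivers oxygen anti to the carbinol substituent, which sets the epoxide carbon as R and gives the erythro (1S,2R) epoxy alcohol (the carbinol descriptor changes only because the priorities change), the unreacted (S)-alcohol being removed by chromatography.

Step 10
Reactants: 10 4β→6 dimer whose middle C4 carries a β-[2-hydroxy-4,6-bis(benzyloxy)phenyl] group; 13 (S)-[3,4-bis(benzyloxy)phenyl][(2R)-oxiran-2-yl]methanol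
Product: 14 aryl ether of 10 in which the phenol oxygen carries the (R)-[3,4-bis(benzyloxy)phenyl][(2R)-oxiran-2-yl]methyl group (threo)
Conditions: 13 (1.5 equiv), PPh3, DIAD, toluene (concentrated), ultrasound, 0 °C → rt
Reagents that add atoms: none
Why: Mitsunobu etherification, in which the phenol (the only acidic OH) attacks the alkoxyphosphonium ion of the secondary carbinol by SN2 with inversion, turning the (1S) alcohol into the (1R) aryl ether without touching the epoxide carbon, while the electron-withdrawing epoxide next to the benzylic carbon disfavours ionisation.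

Step 11
Reactants: 14 aryl ether of 10 carrying the (R)-[3,4-bis(benzyloxy)phenyl][(2R)-oxiran-2-yl]methyl group
Product: 15 protected trimer with free bottom 3-OH (bottom unit: 5,7,3',4'-tetra-O-benzyl-epicatechin bonded through C8 to the β position of middle C4)
Conditions: AuCl3 (5 mol %), AgOSO2CF3 (15 mol %), 4 Å MS, ClCH2CH2Cl, 0 °C → rt
Reagents that add atoms: none
Why: The cationic trivalent gold species formed from AuCl3 and AgOSO2CF3 binds the epoxide oxygen, the free ring carbon lying between the ether oxygen and a benzyloxy group (para to the second benzyloxy group) attacks the CH2 terminus in an SN2-like Friedel–Crafts alkylation, and loss of the arene proton restores aromaticity and releases the 3-OH. The closest known reaction type is the gold- or Lewis-acid-catalysed cycloalkylation of aryl glycidyl ethers to chroman-3-ols, which has been used to make flavan-3-ols from aryl 1-aryl-2,3-epoxypropyl ethers. The pyran ring of the bottom unit closes in the 6-endo-tet mode, both epoxide carbons ending up in the new ring. No stereocenter is created: the benzylic C2–O bond and the C3–O bond stay intact, so the (2R,3R) configuration laid down by the kinetic resolution and the Mitsunobu inversion is carried over. The step needs 6-endo attack at the primary carbon instead of 5-exo attack at C3, which the unhindered CH2 terminus and the inductively deactivated internal carbon should secure, and it needs the 4→8 connectivity, which is fixed because the only free carbon ortho to the ether oxygen is the one used, the other ortho carbon carrying C4 of the middle unit. The mild catalytic activation at or below room temperature is chosen so that the doubly activated benzylic ether and the interflavan bonds are not ionised.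

Step 12
Reactants: 15 protected trimer with free bottom 3-OH; 5 3,4,5-tris(benzyloxy)benzoic acid
Product: 16 perbenzylated 8,8-dibromo trimer tris[3,4,5-tris(benzyloxy)benzoate]
Conditions: 5 (3 equiv), DCC, DMAP, CH2Cl2, rt
Reagents that add atoms: none
Why: Steglich esterification of the single free hydroxyl, the axial 3-OH of the bottom unit, driven by excess acid; no stereocenter is affected.

Step 13
Reactants: 16 perbenzylated 8,8-dibromo trimer tris[3,4,5-tris(benzyloxy)benzoate]
Product: 17 epicatechin 3-O-gallate-(4β→6)-epicatechin 3-O-gallate-(4β→8)-epicatechin 3-O-gallate (target)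
Conditions: H2 (1 atm), Pd(OH)2/C, Et3N (2.2 equiv), THF/MeOH, rt; filtration under Ar, then AcOH
Reagents that add atoms: none
Why: Catalytic hydrogenolysis on palladium should cleave all twenty-one benzyl ethers and both aryl–bromine bonds, Et3N taking up the HBr so that the acid-labile interflavan bonds are not endangered, while the gallate esters, the C4–aryl bonds and the stereocenters are not reduced.

Compound list
1 | (−)-epicatechin | O[C@@H]1Cc2c(O)cc(O)cc2O[C@@H]1c1ccc(O)c(O)c1 | starting material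
2 | 5,7,3',4'-tetra-O-benzyl-(−)-epicatechin | O[C@@H]1Cc2c(OCc3ccccc3)cc(OCc3ccccc3)cc2O[C@@H]1c1ccc(OCc2ccccc2)c(OCc2ccccc2)c1 | intermediate
3 | 8-bromo-5,7,3',4'-tetra-O-benzyl-(−)-epicatechin | O[C@@H]1Cc2c(OCc3ccccc3)cc(OCc3ccccc3)c(Br)c2O[C@@H]1c1ccc(OCc2ccccc2)c(OCc2ccccc2)c1 | intermediate
4 | 8-bromo-4β-(2-ethoxyethoxy)-5,7,3',4'-tetra-O-benzyl-epicatechin (2,3-cis, 3,4-trans) | O[C@@H]1[C@@H](OCCOCC)c2c(OCc3ccccc3)cc(OCc3ccccc3)c(Br)c2O[C@@H]1c1ccc(OCc2ccccc2)c(OCc2ccccc2)c1 | intermediate
5 | 3,4,5-tris(benzyloxy)benzoic acid | OC(=O)c1cc(OCc2ccccc2)c(OCc2ccccc2)c(OCc2ccccc2)c1 | starting material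
6 | 8-bromo-4β-(2-ethoxyethoxy)-5,7,3',4'-tetra-O-benzyl-epicatechin 3-O-[3,4,5-tris(benzyloxy)benzoate] | O=C(O[C@@H]1[C@@H](OCCOCC)c2c(OCc3ccccc3)cc(OCc3ccccc3)c(Br)c2O[C@@H]1c1ccc(OCc2ccccc2)c(OCc2ccccc2)c1)c1cc(OCc2ccccc2)c(OCc2ccccc2)c(OCc2ccccc2)c1 | intermediate
7 | 8-bromo-4β-[(2,6-dimethylphenyl)thio]-5,7,3',4'-tetra-O-benzyl-epicatechin 3-O-[3,4,5-tris(benzyloxy)benzoate] | O=C(O[C@@H]1[C@@H](Sc2c(C)cccc2C)c2c(OCc3ccccc3)cc(OCc3ccccc3)c(Br)c2O[C@@H]1c1ccc(OCc2ccccc2)c(OCc2ccccc2)c1)c1cc(OCc2ccccc2)c(OCc2ccccc2)c(OCc2ccccc2)c1 | intermediate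
8 | 4β→6 dimer: top unit 8-bromo-tetra-O-benzyl-epicatechin 3-O-tribenzylgallate, middle unit 8-bromo-4β-(2-ethoxyethoxy)-tetra-O-benzyl-epicatechin 3-O-tribenzylgallate | O=C(c1cc(OCc2ccccc2)c(OCc2ccccc2)c(OCc2ccccc2)c1)O[C@@H]1[C@@H](OCCOCC)c2c(OCc3ccccc3)c([C@H]3c4c(OCc5ccccc5)cc(OCc5ccccc5)c(Br)c4O[C@H](c4ccc(OCc5ccccc5)c(OCc5ccccc5)c4)[C@@H]3OC(=O)c3cc(OCc4ccccc4)c(OCc4ccccc4)c(OCc4ccccc4)c3)c(OCc3ccccc3)c(Br)c2O[C@@H]1c1ccc(OCc2ccccc2)c(OCc2ccccc2)c1 | intermediate
9 | 3,5-bis(benzyloxy)phenol | Oc1cc(OCc2ccccc2)cc(OCc2ccccc2)c1 | starting material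
10 | dimer 8 with the middle 4β-(2-ethoxyethoxy) group replaced by a 4β-[2-hydroxy-4,6-bis(benzyloxy)phenyl] group | O=C(c1cc(OCc2ccccc2)c(OCc2ccccc2)c(OCc2ccccc2)c1)O[C@@H]1[C@@H](c2c(OCc3ccccc3)cc(OCc3ccccc3)cc2O)c2c(OCc3ccccc3)c([C@H]3c4c(OCc5ccccc5)cc(OCc5ccccc5)c(Br)c4O[C@H](c4ccc(OCc5ccccc5)c(OCc5ccccc5)c4)[C@@H]3OC(=O)c3cc(OCc4ccccc4)c(OCc4ccccc4)c(OCc4ccccc4)c3)c(OCc3ccccc3)c(Br)c2O[C@@H]1c1ccc(OCc2ccccc2)c(OCc2ccccc2)c1 | intermediate
11 | 3,4-bis(benzyloxy)benzaldehyde | O=Cc1ccc(OCc2ccccc2)c(OCc2ccccc2)c1 | starting material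
12 | rac-1-[3,4-bis(benzyloxy)phenyl]prop-2-en-1-ol (racemate) | OC(C=C)c1ccc(OCc2ccccc2)c(OCc2ccccc2)c1 | intermediate
13 | (S)-[3,4-bis(benzyloxy)phenyl][(2R)-oxiran-2-yl]methanol (erythro) | O[C@@H](c1ccc(OCc2ccccc2)c(OCc2ccccc2)c1)[C@H]1CO1 | intermediate
14 | key-step precursor: 10 O-alkylated at the phenol with the (R)-[3,4-bis(benzyloxy)phenyl][(2R)-oxiran-2-yl]methyl group (threo) | O=C(c1cc(OCc2ccccc2)c(OCc2ccccc2)c(OCc2ccccc2)c1)O[C@@H]1[C@@H](c2c(OCc3ccccc3)cc(OCc3ccccc3)cc2O[C@H](c2ccc(OCc3ccccc3)c(OCc3ccccc3)c2)[C@H]2CO2)c2c(OCc3ccccc3)c([C@H]3c4c(OCc5ccccc5)cc(OCc5ccccc5)c(Br)c4O[C@H](c4ccc(OCc5ccccc5)c(OCc5ccccc5)c4)[C@@H]3OC(=O)c3cc(OCc4ccccc4)c(OCc4ccccc4)c(OCc4ccccc4)c3)c(OCc3ccccc3)c(Br)c2O[C@@H]1c1ccc(OCc2ccccc2)c(OCc2ccccc2)c1 | intermediate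
15 | key-step product: protected 4β→6, 4β→8 trimer, top and middle units as 8-bromo 3-O-tribenzylgallates, bottom unit (2R,3R) tetra-O-benzyl with free 3-OH | O=C(c1cc(OCc2ccccc2)c(OCc2ccccc2)c(OCc2ccccc2)c1)O[C@@H]1[C@@H](c2c(OCc3ccccc3)cc(OCc3ccccc3)c3c2O[C@H](c2ccc(OCc4ccccc4)c(OCc4ccccc4)c2)[C@H](O)C3)c2c(OCc3ccccc3)c([C@H]3c4c(OCc5ccccc5)cc(OCc5ccccc5)c(Br)c4O[C@H](c4ccc(OCc5ccccc5)c(OCc5ccccc5)c4)[C@@H]3OC(=O)c3cc(OCc4ccccc4)c(OCc4ccccc4)c(OCc4ccccc4)c3)c(OCc3ccccc3)c(Br)c2O[C@@H]1c1ccc(OCc2ccccc2)c(OCc2ccccc2)c1 | intermediate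
16 | 15 esterified at the bottom 3-OH with 3,4,5-tris(benzyloxy)benzoic acid (perbenzylated dibromo trimer trigallate) | O=C(c1cc(OCc2ccccc2)c(OCc2ccccc2)c(OCc2ccccc2)c1)O[C@@H]1[C@@H](c2c(OCc3ccccc3)cc(OCc3ccccc3)c3c2O[C@H](c2ccc(OCc4ccccc4)c(OCc4ccccc4)c2)[C@H](OC(=O)c2cc(OCc4ccccc4)c(OCc4ccccc4)c(OCc4ccccc4)c2)C3)c2c(OCc3ccccc3)c([C@H]3c4c(OCc5ccccc5)cc(OCc5ccccc5)c(Br)c4O[C@H](c4ccc(OCc5ccccc5)c(OCc5ccccc5)c4)[C@@H]3OC(=O)c3cc(OCc4ccccc4)c(OCc4ccccc4)c(OCc4ccccc4)c3)c(OCc3ccccc3)c(Br)c2O[C@@H]1c1ccc(OCc2ccccc2)c(OCc2ccccc2)c1 | intermediate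
17 | epicatechin 3-O-gallate-(4β→6)-epicatechin 3-O-gallate-(4β→8)-epicatechin 3-O-gallate | O=C(O[C@@H]1[C@@H](c2c(O)cc3c(c2O)[C@H](c2c(O)cc(O)c4c2O[C@H](c2ccc(O)c(O)c2)[C@H](OC(=O)c2cc(O)c(O)c(O)c2)C4)[C@@H](OC(=O)c2cc(O)c(O)c(O)c2)[C@@H](c2ccc(O)c(O)c2)O3)c2c(O)cc(O)cc2O[C@@H]1c1ccc(O)c(O)c1)c1cc(O)c(O)c(O)c1 | target

Total step count: 13. Longest linear sequence: 11 steps (steps 1–7 and 10–13, from (−)-epicatechin); the epoxy alcohol branch (steps 8 and 9) joins at step 10.

Steps most likely to fail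

Step 11. The crowded, acid-sensitive substrate may ionise at the doubly activated benzylic C2–O ether, may close in the 5-exo mode, or may not cyclise at a useful rate. In that case the bottom unit is brought in ready-made. The fallback sets out from 8 and 2: BF3·OEt2 in CH2Cl2 at −78 → −30 °C ionises the ethoxyethyl ether of 8 in the presence of an excess of 2, whose C8 captures the C4 cation on the β face. This is the standard flavan-4-yl cation coupling at C8 of procyanidin synthesis and should give 15 directly, where the route is rejoined. It needs no compound outside the list (F0), and it also bypasses steps 7 and 10, so it covers a failure of the etherification as well.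

Step 6. The cation may be consumed by chain growth at the C6 positions of 7 and 8. The iodine promoter may also iodinate a free C6, or leak onto the ether leaving group of 6. In that case the order of the two activations is inverted. The fallback sets out from 6 and 7: 6 is ionised with BF3·OEt2 at −78 °C in the presence of an excess of 7, whose hindered sulfide is inert to the hard acid and whose C6 attacks. This should give the 4β→6 dimer carrying the 4β-[(2,6-dimethylphenyl)thio] group on the middle unit F1. The sulfide of F1 is then ionised with AgBF4 in THF at 0 °C in the presence of 9, which is arylated at C2 as in step 7, and the route is rejoined at 10.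

Step 13. The one-pot deprotection may stall through catalyst poisoning by bromide or partial debenzylation. It may also damage the product through acid-induced cleavage of interflavan bonds, base-induced epimerisation at C2, or oxidation of the free gallates. In that case the two reductions are separated. The fallback sets out from 16: radical hydrodebromination with Bu3SnH and AIBN in toluene at 90 °C should give the bromine-free perbenzylated trimer trigallate F2. F2 is then debenzylated under neutral conditions (H2, Pd(OH)2/C, THF/MeOH, rt), and the route is rejoined at 17.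

Further compounds
F0 | step 11 | none | none
F1 | step 6 | 4β→6 dimer with the 4β-[(2,6-dimethylphenyl)thio] group on the middle unit (top and middle units 8-bromo-tetra-O-benzyl-epicatechin 3-O-tribenzylgallates) | O=C(c1cc(OCc2ccccc2)c(OCc2ccccc2)c(OCc2ccccc2)c1)O[C@@H]1[C@@H](Sc2c(C)cccc2C)c2c(OCc3ccccc3)c([C@H]3c4c(OCc5ccccc5)cc(OCc5ccccc5)c(Br)c4O[C@H](c4ccc(OCc5ccccc5)c(OCc5ccccc5)c4)[C@@H]3OC(=O)c3cc(OCc4ccccc4)c(OCc4ccccc4)c(OCc4ccccc4)c3)c(OCc3ccccc3)c(Br)c2O[C@@H]1c1ccc(OCc2ccccc2)c(OCc2ccccc2)c1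
F2 | step 13 | bromine-free perbenzylated trimer trigallate (16 with both C8 bromines replaced by hydrogen) | O=C(c1cc(OCc2ccccc2)c(OCc2ccccc2)c(OCc2ccccc2)c1)O[C@@H]1[C@@H](c2c(OCc3ccccc3)cc(OCc3ccccc3)c3c2O[C@H](c2ccc(OCc4ccccc4)c(OCc4ccccc4)c2)[C@H](OC(=O)c2cc(OCc4ccccc4)c(OCc4ccccc4)c(OCc4ccccc4)c2)C3)c2c(OCc3ccccc3)c([C@H]3c4c(OCc5ccccc5)cc(OCc5ccccc5)cc4O[C@H](c4ccc(OCc5ccccc5)c(OCc5ccccc5)c4)[C@@H]3OC(=O)c3cc(OCc4ccccc4)c(OCc4ccccc4)c(OCc4ccccc4)c3)c(OCc3ccccc3)cc2O[C@@H]1c1ccc(OCc2ccccc2)c(OCc2ccccc2)c1
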